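## The problem

Target 21 is a flavan: a chroman (rings A and C) that carries ring B at C2, its only stereocentre, of (S) configuration. With no second stereocentre to relay from, C2 has to be set by a reagent or catalyst. Because it is a benzylic ether carbon para to the 4'-hydroxyl, it can open to a quinone methide under base, acid or heat, so every later step must be gentle towards it. Ring A bears a 1,1-dimethylallyl group at C6 beside the C7 phenol; ring B is a catechol flanked by prenyl groups at C2' and C5', the former wedged between C1' and O3'. These three allyl units cyclise onto their neighbouring phenols under acid and would be saturated by hydrogenation, and the catechol is oxidised by air in base, which rules out acidic, hydrogenolytic or strongly basic deprotection at the end. The skeleton itself is plain: two arenes joined by a three-carbon chain, with O1 bridging C8a and C2. The enabling feature is that C2 is attached to C1' of ring B para to O4'. Oxidation of a ring B catechol to the o-quinone and a proton shift turn an unfunctionalised C2 methylene into the methide carbon of a p-quinone methide, six atoms from the C8a oxygen, so O1–C2, ring C and the stereocentre can arise in one operation from an achiral 1,3-diarylpropane. Each ring B prenyl group is ortho to a catechol oxygen and so maps onto an aromatic Claisen rearrangement, which lets these groups be withheld until the oxidation is over.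

## Retrosynthesis

**C7 ester.** Target 21 is traced to its C7 pivalate 20; only the ester C–O bond is cut. An acyl group is preferred over an acetal or a silyl ether because it leaves by hydride at low temperature, where neither the allyl groups nor C2 are at risk, and because it damps the nucleophilicity of ring A in the oxidative step. The forward reaction only has to tolerate the two free catechol protons.

**Ring B prenyl groups.** In 20 the bonds C2'–CH2 and C5'–CH2 are cut, leading back by two [3,3] shifts (through the mono-rearranged phenol 19) to the bis(1,1-dimethylallyl) ether 18. This is preferred over direct C-prenylation or cross-coupling because each allyl group is placed by the oxygen it leaves: O4' can deliver only to C5' and O3' only to C2'. Ether 18 comes from the bis(propargyl) ether 17 by semihydrogenation, and 17 from catechol 15 and the tertiary propargylic chloride 16. Precursor 15 is simpler by ten carbons and two trisubstituted alkenes. The forward sequence must etherify two adjacent oxygens with tertiary groups and rearrange them without ionisation.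

**O1–C2 (key cut).** In 15 the O1–C2 bond is cut, giving the achiral triphenol 12. The neighbouring cut O1–C8a would need a stereodefined benzylic alcohol and an aryl halide, and a C–C cut in ring C would leave C2 unaddressed; O1–C2 alone lets the stereocentre be created from a CH2 group. The forward reaction runs through o-quinone 13 and p-quinone methide 14. It must oxidise only the catechol, tautomerise only towards C2 and close ring C on one face of the methide. The prenyl groups are absent at this stage for a reason: with a prenyl group next to a quinone carbonyl the proton shift would run into that side chain and end in a 2,2-dimethylchromene.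

**C4–C4a.** Triphenol 12 arises by desilylation of 11, in which the aryl–alkyl bond C4a–C4 is cut to give aryl bromide 6 and allyl arene 9 (used as its borane 10). Cuts at C3–C4 or C2–C3 would call for carbonyl chemistry followed by deoxygenation or alkene reduction, which the terminal alkene of ring A would not survive. Hydroboration and cross-coupling deliver the saturated chain directly from two halves of similar size. The borane must be formed before 6 is present, and the coupling must tolerate a free ortho phenol.

**Ring A.** Bromide 6 is traced to phenol 5 by removing bromine, which sits ortho to the only free hydroxyl. Phenol 5 comes from bis(pivalate) 4 by cleavage of the one ester that is not shielded by the quaternary carbon. Cutting the aryl–CMe2 bond of 4 gives bromide 2 and allylboronate 3, and 2 is the bis(pivalate) of commercial 1. A monobromide is chosen so that the quaternary carbon is installed at a single C–Br bond and no statistical mono-coupling of a symmetrical dihalide is needed. The forward coupling must join at the γ-carbon of the allyl unit.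

**Ring B.** Allyl arene 9 is the bis(silyl ether) of 4-allylcatechol 8, which comes from eugenol 7 by O-demethylation. Ring B with its three-carbon chain is therefore bought.

## Roads not taken

Alternative 1: The cut falls on C2'–CH2 and C5'–CH2. The defining step is the thermal double Claisen rearrangement of the 7-O-silyl bis(1,1-dimethylallyl) ether A2 to the 7-O-silyl target A1.
- Merits: no reagent, forced regiochemistry, both prenyl groups in one operation, and a long-established reaction type.
- Weak points: as a strategy it says nothing about ring C or C2. The flavan with its stereocentre would have to come from a separate sequence (typically asymmetric ketone reduction and Mitsunobu closure). The silyl ether of A1 must then be removed with fluoride from a 4'-hydroxyflavan, where phenoxide formation invites ring-opening at C2.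
- Comparison: the chosen plan uses the same rearrangement as a supporting step (step 12) and so carries the same thermal risk. Alternative 1 is better in that its key step is precedented, whereas step 9 is not. Against that the chosen plan sets the creation of ring C and C2 from an achiral, unoxygenated chain and a final deprotection by hydride.

Alternative 2: Here C3=C4 is cut. The diene A4, the (S)-1-arylallyl ether of a 2-vinylphenol, is closed by the second-generation Grubbs catalyst to the 2H-chromene A3 with loss of ethylene.
- Merits: the stereocentre would be set beforehand in an acyclic allyl aryl ether by asymmetric allylic etherification (for instance [Ir(cod)Cl]2 with a chiral phosphoramidite), a predictable source of configuration, and the metathesis is reliable. In predictability of the enantioselective step this road is better than the chosen one.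
- Weak points: A3 is a 2-aryl-2H-chromene, which can open electrocyclically to an o-quinone methide and so lose C2. The C3=C4 bond is made only to be reduced again, and that reduction must spare the aryl bromide and the benzylic, allylic C2–O bond. The coupling at the C6 bromide, both ring B prenyl groups and three protecting-group removals still lie ahead, and the methoxymethyl ether needs acid that the finished allylphenols do not tolerate.
- Comparison: the chosen plan is shorter, has no redox detour and ends with hydride rather than acid. It has to set an unprecedented key step against the secure stereochemistry of this road.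

Alternative 3: The cut is O1–C8a. The bromo alcohol A6, an (S)-1,3-diarylpropan-1-ol with bromine at C8a, is cyclised with Pd(OAc)2, a bulky di-tert-butylbiarylphosphine and Cs2CO3 to the tris(methoxymethyl) ether A5 of the target.
- Merits: the C2–O bond is never broken, so the configuration from a reliable ketone reduction is carried through unchanged, and ring B arrives fully prenylated. In security of configuration and in convergence this road is stronger than the chosen one.
- Weak points: a secondary benzylic alkoxide on palladium is prone to β-hydride elimination (ketone plus reduced arene), aggravated here by the 2'-prenyl group beside the carbinol. The tetrasubstituted, doubly prenylated ring B ketone is a long synthesis in itself. Three methoxymethyl ethers must finally be cleaved by acid next to three allyl groups, each placed to cyclise onto the phenol being freed.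
- Comparison: the chosen plan needs neither a stereocentre nor an oxygen at C2 in its precursor, builds ring B from a bought allylbenzene and finishes under non-acidic conditions. What it gives up is the certainty of configuration that A6 would offer.

Key step: step 9

Assumption: the sense of induction of the BINOL-derived phosphoric acid in step 9 cannot be predicted with confidence; (R)-TRIP is written, and its antipode would be used if the (2R)-flavan were favoured.

## Route

Step 1
Reactants: 1 4-bromobenzene-1,3-diol (4-bromoresorcinol)
Product: 2 4-bromo-1,3-phenylene bis(2,2-dimethylpropanoate)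
Conditions: PivCl (2.4 equiv), Et3N, DMAP (cat.), CH2Cl2, 0 °C to rt
Reagents that add atoms: pivaloyl chloride, CC(C)(C)C(Cl)=O
Why: Exhaustive O-acylation of both phenols with nucleophilic catalysis by DMAP; the two esters are told apart later by the steric bias that step 2 creates.

Step 2
Reactants: 2 4-bromo-1,3-phenylene bis(2,2-dimethylpropanoate); 3 prenylboronic acid pinacol ester
Product: 4 4-(2-methylbut-3-en-2-yl)-1,3-phenylene bis(2,2-dimethylpropanoate)
Conditions: 3 (1.5 equiv), Pd(OAc)2 (cat.), biarylphosphine ligand selected for γ (branched) selectivity, aq. K3PO4, THF, 40 °C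
Reagents that add atoms: none
Why: Ligand-controlled γ-selective Suzuki–Miyaura allyl–aryl coupling: SE2' transmetalation puts palladium on the tertiary carbon and fast reductive elimination gives the aryl–CMe2–CH=CH2 unit; there is only one C–Br bond, so no site issue arises.

Step 3
Reactants: 4 4-(2-methylbut-3-en-2-yl)-1,3-phenylene bis(2,2-dimethylpropanoate)
Product: 5 5-hydroxy-2-(2-methylbut-3-en-2-yl)phenyl pivalate
Conditions: K2CO3 (0.5 equiv), MeOH, 0 °C, monitored
Reagents that add atoms: none
Why: Base-mediated methanolysis (transesterification) of an aryl ester; the pivalate flanked by two ring hydrogens reacts, the one beside the quaternary carbon is shielded, and the phenoxide formed by the first cleavage deactivates the remaining ester.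

Step 4
Reactants: 5 5-hydroxy-2-(2-methylbut-3-en-2-yl)phenyl pivalate
Product: 6 4-bromo-5-hydroxy-2-(2-methylbut-3-en-2-yl)phenyl pivalate
Conditions: NBS (1.0 equiv), i-Pr2NH (cat.), CH2Cl2, −20 to 0 °C
Reagents that add atoms: N-bromosuccinimide, O=C1CCC(=O)N1Br
Why: Electrophilic aromatic bromination ortho to the free phenol; the para position is blocked and the ortho site between hydroxyl and pivalate is the more hindered, and the phenol reacts far faster than the neopentyl-type terminal alkene.

Step 5
Reactants: 7 eugenol (4-allyl-2-methoxyphenol)
Product: 8 4-allylbenzene-1,2-diol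
Conditions: BBr3, CH2Cl2, −78 to 0 °C; then H2O
Reagents that add atoms: none
Why: Lewis-acid cleavage of the aryl methyl ether (bromide attacks the O-methyl group of the boron complex); the low temperature keeps HBr from adding to the allyl group.

Step 6
Reactants: 8 4-allylbenzene-1,2-diol
Product: 9 4-allyl-1,2-bis(tert-butyldimethylsilyloxy)benzene
Conditions: TBSCl (2.3 equiv), imidazole, DMF, rt
Reagents that add atoms: tert-butyldimethylsilyl chloride, CC(C)(C)[Si](C)(C)Cl
Why: Standard silylation of both catechol oxygens; it removes the acidic protons before hydroboration and masks the catechol against oxidation during the coupling.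

Step 7
Reactants: 9 4-allyl-1,2-bis(tert-butyldimethylsilyloxy)benzene; 6 4-bromo-5-hydroxy-2-(2-methylbut-3-en-2-yl)phenyl pivalate
Product: 11 4-{3-[3,4-bis(tert-butyldimethylsilyloxy)phenyl]propyl}-5-hydroxy-2-(2-methylbut-3-en-2-yl)phenyl pivalate, via B-alkyl-9-BBN adduct 10 (not isolated)
Conditions: 9 (1.3 equiv), 9-BBN (1.25 equiv), THF, 0 °C to rt; then aq. K3PO4, 6, Pd(OAc)2 (cat.), SPhos, THF, 50 °C
Reagents that add atoms: none
Why: Anti-Markovnikov hydroboration of the terminal alkene followed by B-alkyl Suzuki–Miyaura coupling; aqueous base destroys any residual B–H before 6 is added, so its 1,1-dimethylallyl group is not hydroborated, and the electron-rich dialkylbiarylphosphine allows oxidative addition into the bromophenol.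

Step 8
Reactants: 11 4-{3-[3,4-bis(tert-butyldimethylsilyloxy)phenyl]propyl}-5-hydroxy-2-(2-methylbut-3-en-2-yl)phenyl pivalate
Product: 12 4-[3-(3,4-dihydroxyphenyl)propyl]-5-hydroxy-2-(2-methylbut-3-en-2-yl)phenyl pivalate
Conditions: KHF2, MeOH, rt, Ar
Reagents that add atoms: none
Why: Fluoride cleavage of aryl silyl ethers under near-neutral conditions, which leaves the hindered aryl pivalate and the air-sensitive catechol intact.

Step 9
Reactants: 12 4-[3-(3,4-dihydroxyphenyl)propyl]-5-hydroxy-2-(2-methylbut-3-en-2-yl)phenyl pivalate
Product: 15 (S)-2-(3,4-dihydroxyphenyl)-6-(2-methylbut-3-en-2-yl)chroman-7-yl pivalate, via ortho-quinone 13 (not isolated), via para-quinone methide 14 (not isolated)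
Conditions: Ag2O (1.0 equiv), Na2SO4, CH2Cl2, −20 °C, cold filtration through Celite under Ar; then (R)-TRIP [3,3'-bis(2,4,6-triisopropylphenyl)-BINOL hydrogen phosphate] (10 mol %), 4 Å MS, CH2Cl2/toluene, high dilution, −40 °C
Reagents that add atoms: none
Why: Proposed new method: Ag2O takes two electrons and two protons from the catechol of 12 to give the 4-alkyl-o-quinone 13; after the silver is filtered off cold, the phosphoric acid mediates the shift of a C2 hydrogen to O3', giving the 2-hydroxy-p-quinone methide 14, and the C8a phenol adds to the methide carbon (oxa-1,6-addition), driven by return of ring B to the aromatic catechol. The closest known reaction types are the o-quinone to p-quinone methide tautomerisation with intramolecular phenol capture and chiral phosphoric acid catalysed 1,6-additions to p-quinone methides; joining them in one enantioselective cascade that starts from a plain CH2 group is new. Ring C closes in the 6-exo-trig mode, O1 attacking the exocyclic C2=C1' bond. The C2 stereocentre is controlled by the catalyst: the phosphate is expected to hold the quinone methide through O4' and the O3' hydroxyl and the attacking phenol through its P=O oxygen, so that one face of the planar methide is offered. The step needs oxidation at the catechol only (the monophenol, the pivalate and the alkene are inert to Ag2O) and tautomerisation towards C2 only (the propyl chain is the sole alkyl group on the quinone). It needs O- rather than C-attack, which the substrate secures because C5 of ring A is meta to both oxygens and C8 cannot reach C2. Re-oxidation of 15 is avoided by using one equivalent of oxidant and removing the silver before cyclisation, and high dilution suppresses intermolecular addition.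

Step 10
Reactants: 15 (S)-2-(3,4-dihydroxyphenyl)-6-(2-methylbut-3-en-2-yl)chroman-7-yl pivalate; 16 3-chloro-3-methylbut-1-yne
Product: 17 (S)-2-[3,4-bis(2-methylbut-3-yn-2-yloxy)phenyl]-6-(2-methylbut-3-en-2-yl)chroman-7-yl pivalate
Conditions: 16 (4 equiv), DBU, CuCl2 (cat.), MeCN, 0 °C, Ar
Reagents that add atoms: none
Why: Copper-catalysed O-propargylation of phenols with a tertiary propargylic chloride (through a copper acetylide-derived electrophile), which tolerates hindered oxygens; the pivalate keeps O7 out of the reaction and the low temperature limits base-induced opening at C2.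

Step 11
Reactants: 17 (S)-2-[3,4-bis(2-methylbut-3-yn-2-yloxy)phenyl]-6-(2-methylbut-3-en-2-yl)chroman-7-yl pivalate
Product: 18 (S)-2-[3,4-bis(2-methylbut-3-en-2-yloxy)phenyl]-6-(2-methylbut-3-en-2-yl)chroman-7-yl pivalate
Conditions: H2 (1 atm), Pd/CaCO3 poisoned with Pb(OAc)2 (Lindlar catalyst), quinoline, EtOAc, rt, stopped after 2 equiv H2
Reagents that add atoms: none
Why: Lindlar semihydrogenation; terminal alkynes bind the poisoned catalyst far more strongly than the hindered terminal alkenes, so the ring A vinyl group and the new vinyl ethers should persist if uptake is monitored.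

Step 12
Reactants: 18 (S)-2-[3,4-bis(2-methylbut-3-en-2-yloxy)phenyl]-6-(2-methylbut-3-en-2-yl)chroman-7-yl pivalate
Product: 20 (S)-2-[3,4-dihydroxy-2,5-bis(3-methylbut-2-en-1-yl)phenyl]-6-(2-methylbut-3-en-2-yl)chroman-7-yl pivalate, via mono-rearranged phenol 19 (not isolated)
Conditions: N,N-diethylaniline, 130 °C, Ar
Reagents that add atoms: none
Why: Two successive aromatic Claisen rearrangements ([3,3] shift, then tautomerisation): the O4' allyl group can reach only C5' and the O3' allyl group only C2', and allylic transposition turns each 1,1-dimethylallyl ether into a prenyl group; the weakly basic solvent suppresses acid-promoted ether ionisation and chroman formation, and C2 takes no part (19 is drawn for O4' reacting first; the other order converges on 20).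

Step 13
Reactants: 20 (S)-2-[3,4-dihydroxy-2,5-bis(3-methylbut-2-en-1-yl)phenyl]-6-(2-methylbut-3-en-2-yl)chroman-7-yl pivalate
Product: 21 (2S)-4-[7-hydroxy-6-(2-methylbut-3-en-2-yl)chroman-2-yl]-3,6-bis(3-methylbut-2-en-1-yl)benzene-1,2-diol
Conditions: i-Bu2AlH (DIBAL-H, 5 equiv), CH2Cl2, −78 to 0 °C; aq. KNaC4H4O6 (Rochelle salt), Ar
Reagents that add atoms: none
Why: Reductive cleavage of the aryl pivalate by hydride after the two catechol protons are consumed; no acid, no strong base at temperature and no hydrogenation, so the three allyl groups, the catechol and the C2 configuration should be preserved.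

## Compound list

1 | 4-bromobenzene-1,3-diol | Oc1ccc(Br)c(O)c1 | starting material
2 | 4-bromo-1,3-phenylene bis(2,2-dimethylpropanoate) | CC(C)(C)C(=O)Oc1ccc(Br)c(OC(=O)C(C)(C)C)c1 | intermediate
3 | prenylboronic acid pinacol ester | CC(C)=CCB1OC(C)(C)C(C)(C)O1 | starting material
4 | 4-(2-methylbut-3-en-2-yl)-1,3-phenylene bis(2,2-dimethylpropanoate) | C=CC(C)(C)c1ccc(OC(=O)C(C)(C)C)cc1OC(=O)C(C)(C)C | intermediate
5 | 5-hydroxy-2-(2-methylbut-3-en-2-yl)phenyl pivalate | C=CC(C)(C)c1ccc(O)cc1OC(=O)C(C)(C)C | intermediate
6 | 4-bromo-5-hydroxy-2-(2-methylbut-3-en-2-yl)phenyl pivalate | C=CC(C)(C)c1cc(Br)c(O)cc1OC(=O)C(C)(C)C | intermediate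
7 | eugenol | C=CCc1ccc(O)c(OC)c1 | starting material
8 | 4-allylbenzene-1,2-diol | C=CCc1ccc(O)c(O)c1 | intermediate
9 | 4-allyl-1,2-bis(tert-butyldimethylsilyloxy)benzene | C=CCc1ccc(O[Si](C)(C)C(C)(C)C)c(O[Si](C)(C)C(C)(C)C)c1 | intermediate
10 | 9-{3-[3,4-bis(tert-butyldimethylsilyloxy)phenyl]propyl}-9-borabicyclo[3.3.1]nonane | CC(C)(C)[Si](C)(C)Oc1ccc(CCCB2C3CCCC2CCC3)cc1O[Si](C)(C)C(C)(C)C | intermediate (not isolated)
11 | 4-{3-[3,4-bis(tert-butyldimethylsilyloxy)phenyl]propyl}-5-hydroxy-2-(2-methylbut-3-en-2-yl)phenyl pivalate | C=CC(C)(C)c1cc(CCCc2ccc(O[Si](C)(C)C(C)(C)C)c(O[Si](C)(C)C(C)(C)C)c2)c(O)cc1OC(=O)C(C)(C)C | intermediate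
12 | 4-[3-(3,4-dihydroxyphenyl)propyl]-5-hydroxy-2-(2-methylbut-3-en-2-yl)phenyl pivalate | C=CC(C)(C)c1cc(CCCc2ccc(O)c(O)c2)c(O)cc1OC(=O)C(C)(C)C | intermediate
13 | 4-[3-(3,4-dioxocyclohexa-1,5-dien-1-yl)propyl]-5-hydroxy-2-(2-methylbut-3-en-2-yl)phenyl pivalate (o-quinone) | C=CC(C)(C)c1cc(CCCC2=CC(=O)C(=O)C=C2)c(O)cc1OC(=O)C(C)(C)C | intermediate (not isolated)
14 | 5-hydroxy-4-[3-(3-hydroxy-4-oxocyclohexa-2,5-dien-1-ylidene)propyl]-2-(2-methylbut-3-en-2-yl)phenyl pivalate (p-quinone methide, alkene geometry not defined) | C=CC(C)(C)c1cc(CCC=C2C=CC(=O)C(O)=C2)c(O)cc1OC(=O)C(C)(C)C | intermediate (not isolated)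
15 | (S)-2-(3,4-dihydroxyphenyl)-6-(2-methylbut-3-en-2-yl)chroman-7-yl pivalate | C=CC(C)(C)c1cc2c(cc1OC(=O)C(C)(C)C)O[C@H](c1ccc(O)c(O)c1)CC2 | intermediate
16 | 3-chloro-3-methylbut-1-yne | C#CC(C)(C)Cl | starting material
17 | (S)-2-[3,4-bis(2-methylbut-3-yn-2-yloxy)phenyl]-6-(2-methylbut-3-en-2-yl)chroman-7-yl pivalate | C=CC(C)(C)c1cc2c(cc1OC(=O)C(C)(C)C)O[C@H](c1ccc(OC(C)(C)C#C)c(OC(C)(C)C#C)c1)CC2 | intermediate
18 | (S)-2-[3,4-bis(2-methylbut-3-en-2-yloxy)phenyl]-6-(2-methylbut-3-en-2-yl)chroman-7-yl pivalate | C=CC(C)(C)c1cc2c(cc1OC(=O)C(C)(C)C)O[C@H](c1ccc(OC(C)(C)C=C)c(OC(C)(C)C=C)c1)CC2 | intermediate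
19 | (S)-2-[4-hydroxy-3-(2-methylbut-3-en-2-yloxy)-5-(3-methylbut-2-en-1-yl)phenyl]-6-(2-methylbut-3-en-2-yl)chroman-7-yl pivalate | C=CC(C)(C)c1cc2c(cc1OC(=O)C(C)(C)C)O[C@H](c1cc(CC=C(C)C)c(O)c(OC(C)(C)C=C)c1)CC2 | intermediate (not isolated)
20 | (S)-2-[3,4-dihydroxy-2,5-bis(3-methylbut-2-en-1-yl)phenyl]-6-(2-methylbut-3-en-2-yl)chroman-7-yl pivalate | C=CC(C)(C)c1cc2c(cc1OC(=O)C(C)(C)C)O[C@H](c1cc(CC=C(C)C)c(O)c(O)c1CC=C(C)C)CC2 | intermediate
21 | (2S)-4-[7-hydroxy-6-(2-methylbut-3-en-2-yl)chroman-2-yl]-3,6-bis(3-methylbut-2-en-1-yl)benzene-1,2-diol | C=CC(C)(C)c1cc2c(cc1O)O[C@H](c1cc(CC=C(C)C)c(O)c(O)c1CC=C(C)C)CC2 | target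

## Step count and least certain steps

Total: 13 steps. Longest linear sequence: 11 steps (steps 1–4 and 7–13, from 1); the ring B branch (steps 5–6) joins at step 7.

**Step 9 (bears the label "Proposed new method:").** The most likely failure is poor facial selectivity. Ring closure on the silver oxide surface or without the catalyst may outrun the catalysed path, and the two geometrical isomers of 14 need not be discriminated alike. Redox exchange between product catechol and remaining quinone would also reopen C2, and the quinone can oligomerise. The fallback uses known chemistry for the same O1–C2 bond; it sets out from bromide 6 and returns at 15.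
- 3,4-Dihydroxybenzaldehyde is silylated (TBSCl, imidazole) to 3,4-bis(tert-butyldimethylsilyloxy)benzaldehyde F1.
- Vinylmagnesium bromide converts it into 1-[3,4-bis(tert-butyldimethylsilyloxy)phenyl]prop-2-en-1-ol F2.
- Heck arylation of F2 with 6 (Pd(OAc)2, Bu4NCl, NaHCO3, DMF, 80 °C) gives, after β-hydride elimination towards the carbinol carbon and tautomerisation, 4-{3-[3,4-bis(tert-butyldimethylsilyloxy)phenyl]-3-oxopropyl}-5-hydroxy-2-(2-methylbut-3-en-2-yl)phenyl pivalate F3.
- Noyori transfer hydrogenation with RuCl(p-cymene)[(R,R)-TsDPEN] in HCO2H/Et3N, which leaves the alkene alone, should give (R)-4-{3-[3,4-bis(tert-butyldimethylsilyloxy)phenyl]-3-hydroxypropyl}-5-hydroxy-2-(2-methylbut-3-en-2-yl)phenyl pivalate F4, by analogy with simple aryl alkyl ketones.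
- Mitsunobu cyclisation (PPh3, DIAD, THF, 0 °C) closes O1–C2 with inversion to (S)-2-[3,4-bis(tert-butyldimethylsilyloxy)phenyl]-6-(2-methylbut-3-en-2-yl)chroman-7-yl pivalate F5.
- KHF2 in MeOH then returns 15.

**Step 12.** The most likely failures are three. The tertiary allyl ethers may ionise (loss of isoprene) in competition with the [3,3] shift into the crowded C2' position. The new o-prenylphenols may close to 2,2-dimethylchromans if traces of acid are present. Configuration at C2 may erode through ring-opening once the 4'-hydroxyl is free at 130 °C. The fallback sets out from 18 and returns at 21. The rearrangement is run in Ac2O with NaOAc at 130 °C, so that each phenol is acetylated as it forms. This gives (S)-4-[6-(2-methylbut-3-en-2-yl)-7-(pivaloyloxy)chroman-2-yl]-3,6-bis(3-methylbut-2-en-1-yl)-1,2-phenylene diacetate F6. The i-Bu2AlH treatment of step 13 then removes the two acetates and the pivalate together and gives 21 directly.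

**Step 10.** The most likely failures are incomplete etherification of the second oxygen next to the first tertiary ether, and base-induced ring-opening at C2 through the 4'-phenoxide before it is alkylated. The fallback sets out from 15 and returns at 18, bypassing 17 and step 11. 2-Methylbut-3-en-2-ol is converted (n-BuLi, Boc2O) into tert-butyl 2-methylbut-3-en-2-yl carbonate F7. Decarboxylative O-allylation of 15 with F7 and Pd(PPh3)4 in THF at 0 °C, under neutral conditions, gives the tertiary ethers by kinetic attack at the substituted allyl terminus and so leads straight to 18.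

**Step 2.** The most likely failure is loss of branched selectivity through σ–π–σ equilibration of the allylpalladium species before reductive elimination, giving the linear prenyl arene; the ortho ester makes this more likely by slowing the coupling. The fallback sets out from 2 and returns at 4. α-Arylation of isobutyraldehyde with 2 ([Pd(allyl)Cl]2, dppf, Cs2CO3, dioxane, 80 °C) gives 2-[2,4-bis(pivaloyloxy)phenyl]-2-methylpropanal F8. Wittig methylenation (Ph3P=CH2, THF, 0 °C) of this non-enolisable aldehyde returns 4.

**Step 7.** The most likely failures are sluggish oxidative addition into the electron-rich bromophenoxide, which gives time for protodeboronation or β-hydride loss from the alkyl group, and partial loss of silyl groups in aqueous base. The fallback sets out from 6 and returns at 12. Silylation of 6 (TBSCl, imidazole) gives 4-bromo-5-(tert-butyldimethylsilyloxy)-2-(2-methylbut-3-en-2-yl)phenyl pivalate F9. The same coupling with borane 10 then gives 4-{3-[3,4-bis(tert-butyldimethylsilyloxy)phenyl]propyl}-5-(tert-butyldimethylsilyloxy)-2-(2-methylbut-3-en-2-yl)phenyl pivalate F10. KHF2 in MeOH removes all three silyl groups and returns 12.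

## Further compounds

F1 | step 9 | 3,4-bis(tert-butyldimethylsilyloxy)benzaldehyde | O=Cc1ccc(O[Si](C)(C)C(C)(C)C)c(O[Si](C)(C)C(C)(C)C)c1
F2 | step 9 | 1-[3,4-bis(tert-butyldimethylsilyloxy)phenyl]prop-2-en-1-ol (racemic) | C=CC(O)c1ccc(O[Si](C)(C)C(C)(C)C)c(O[Si](C)(C)C(C)(C)C)c1
F3 | step 9 | 4-{3-[3,4-bis(tert-butyldimethylsilyloxy)phenyl]-3-oxopropyl}-5-hydroxy-2-(2-methylbut-3-en-2-yl)phenyl pivalate | C=CC(C)(C)c1cc(CCC(=O)c2ccc(O[Si](C)(C)C(C)(C)C)c(O[Si](C)(C)C(C)(C)C)c2)c(O)cc1OC(=O)C(C)(C)C
F4 | step 9 | (R)-4-{3-[3,4-bis(tert-butyldimethylsilyloxy)phenyl]-3-hydroxypropyl}-5-hydroxy-2-(2-methylbut-3-en-2-yl)phenyl pivalate | C=CC(C)(C)c1cc(CC[C@@H](O)c2ccc(O[Si](C)(C)C(C)(C)C)c(O[Si](C)(C)C(C)(C)C)c2)c(O)cc1OC(=O)C(C)(C)C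
F5 | step 9 | (S)-2-[3,4-bis(tert-butyldimethylsilyloxy)phenyl]-6-(2-methylbut-3-en-2-yl)chroman-7-yl pivalate | C=CC(C)(C)c1cc2c(cc1OC(=O)C(C)(C)C)O[C@H](c1ccc(O[Si](C)(C)C(C)(C)C)c(O[Si](C)(C)C(C)(C)C)c1)CC2
F6 | step 12 | (S)-4-[6-(2-methylbut-3-en-2-yl)-7-(pivaloyloxy)chroman-2-yl]-3,6-bis(3-methylbut-2-en-1-yl)-1,2-phenylene diacetate | C=CC(C)(C)c1cc2c(cc1OC(=O)C(C)(C)C)O[C@H](c1cc(CC=C(C)C)c(OC(C)=O)c(OC(C)=O)c1CC=C(C)C)CC2
F7 | step 10 | tert-butyl 2-methylbut-3-en-2-yl carbonate | C=CC(C)(C)OC(=O)OC(C)(C)C
F8 | step 2 | 2-[2,4-bis(pivaloyloxy)phenyl]-2-methylpropanal | CC(C)(C=O)c1ccc(OC(=O)C(C)(C)C)cc1OC(=O)C(C)(C)C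
F9 | step 7 | 4-bromo-5-(tert-butyldimethylsilyloxy)-2-(2-methylbut-3-en-2-yl)phenyl pivalate | C=CC(C)(C)c1cc(Br)c(O[Si](C)(C)C(C)(C)C)cc1OC(=O)C(C)(C)C
F10 | step 7 | 4-{3-[3,4-bis(tert-butyldimethylsilyloxy)phenyl]propyl}-5-(tert-butyldimethylsilyloxy)-2-(2-methylbut-3-en-2-yl)phenyl pivalate | C=CC(C)(C)c1cc(CCCc2ccc(O[Si](C)(C)C(C)(C)C)c(O[Si](C)(C)C(C)(C)C)c2)c(O[Si](C)(C)C(C)(C)C)cc1OC(=O)C(C)(C)C
A1 | alternative 1 | (S)-4-[7-(tert-butyldimethylsilyloxy)-6-(2-methylbut-3-en-2-yl)chroman-2-yl]-3,6-bis(3-methylbut-2-en-1-yl)benzene-1,2-diol | C=CC(C)(C)c1cc2c(cc1O[Si](C)(C)C(C)(C)C)O[C@H](c1cc(CC=C(C)C)c(O)c(O)c1CC=C(C)C)CC2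
A2 | alternative 1 | (S)-2-[3,4-bis(2-methylbut-3-en-2-yloxy)phenyl]-7-(tert-butyldimethylsilyloxy)-6-(2-methylbut-3-en-2-yl)chroman | C=CC(C)(C)c1cc2c(cc1O[Si](C)(C)C(C)(C)C)O[C@H](c1ccc(OC(C)(C)C=C)c(OC(C)(C)C=C)c1)CC2
A3 | alternative 2 | (S)-6-bromo-7-(methoxymethoxy)-2-[3,4-bis(tert-butyldimethylsilyloxy)phenyl]-2H-chromene | Brc1cc2c(cc1OCOC)O[C@H](c1ccc(O[Si](C)(C)C(C)(C)C)c(O[Si](C)(C)C(C)(C)C)c1)C=C2
A4 | alternative 2 | (S)-1-bromo-4-{1-[3,4-bis(tert-butyldimethylsilyloxy)phenyl]allyloxy}-2-(methoxymethoxy)-5-vinylbenzene | C=Cc1cc(Br)c(OCOC)cc1O[C@@H](C=C)c1ccc(O[Si](C)(C)C(C)(C)C)c(O[Si](C)(C)C(C)(C)C)c1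
A5 | alternative 3 | (S)-7-(methoxymethoxy)-2-[3,4-bis(methoxymethoxy)-2,5-bis(3-methylbut-2-en-1-yl)phenyl]-6-(2-methylbut-3-en-2-yl)chroman | C=CC(C)(C)c1cc2c(cc1OCOC)O[C@H](c1cc(CC=C(C)C)c(OCOC)c(OCOC)c1CC=C(C)C)CC2
A6 | alternative 3 | (S)-3-[2-bromo-4-(methoxymethoxy)-5-(2-methylbut-3-en-2-yl)phenyl]-1-[3,4-bis(methoxymethoxy)-2,5-bis(3-methylbut-2-en-1-yl)phenyl]propan-1-ol | C=CC(C)(C)c1cc(CC[C@H](O)c2cc(CC=C(C)C)c(OCOC)c(OCOC)c2CC=C(C)C)c(Br)cc1OCOC
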